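**Retrosynthetic overview**
1. Target ⇐ acetylation/desilylation and CBS reduction of a macrocyclic (Z)-enone ⇐ ring-closing metathesis (C11=C12), which closes the eleven-membered ring last.
2. C1 side arm plus exocyclic methylene ⇐ ketal Claisen rearrangement of a C15-hydroxymethyl cyclohexene, made from the ring ketone by enol triflate formation and Stille coupling.
3. C7–C8 bond with the C8 methyl ⇐ catalytic asymmetric Mukaiyama–Michael addition to a bicyclic enone; C9 ⇐ catalytic allylboration.
4. Five-membered ring ⇐ conjugate addition (quaternary C4) and aldol cyclopentene annulation on (S)-4-silyloxy-3-methylcyclohexenone.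
5. First stereocentre ⇐ Shi epoxidation of the deconjugated ketal of 3-methylcyclohexenone; ring order: six-membered ring A (present from the start) → five-membered ring B → eleven-membered ring C.

Locants and assumption: C15 is the ring carbon bearing the exocyclic CH2 (C17); C1 (bears C14) and C16 (ring-fusion CH) flank it; C2, C3 (OAc) and C4 (quaternary, methyl C18) complete ring A; C5, C6, C7 complete ring B; C8 (methyl C19), C9 (propanoate), C10, C11=C12 (methyl C20), C13 (OAc) and C14 close ring C. In these locants the target is (1R,3S,4S,7R,8S,9S,13R,16S,11Z). The Shi epoxidation of 3 is assumed to follow the usual facial sense for trisubstituted olefins, which calls for the L-fructose-derived ketone. TBS = tert-butyldimethylsilyl.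

**Step 1**
Reactants: 1 3-methylcyclohex-2-en-1-one; 2 ethane-1,2-diol
Product: 3 7-methyl-1,4-dioxaspiro[4.5]dec-7-ene
Conditions: p-TsOH·H2O (2 mol%), benzene, reflux, Dean–Stark
Reagents that add atoms: none
Why: Acid-catalysed deconjugative ketalisation moves the olefin out of conjugation and leaves an isolated trisubstituted olefin suited to electrophilic epoxidation.

**Step 2**
Reactants: 3 7-methyl-1,4-dioxaspiro[4.5]dec-7-ene
Product: 4 (7R,8S)-7,8-epoxy-7-methyl-1,4-dioxaspiro[4.5]decane
Conditions: ent-Shi ketone (L-fructose-derived, 30 mol%), KHSO5 (as 2KHSO5·KHSO4·K2SO4), K2CO3, Bu4NHSO4, MeCN–CH2(OMe)2–aq. buffer (pH 10.5), 0 °C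
Reagents that add atoms: potassium peroxymonosulfate KHSO5, [K+].[O-]S(=O)(=O)OO
Why: Shi asymmetric epoxidation, in which the chiral dioxirane delivers oxygen through a spiro transition state to one face of the trisubstituted olefin and so sets C3 (and C4), the first stereocentres, by metal-free catalysis.

**Step 3**
Reactants: 4 (7R,8S)-7,8-epoxy-7-methyl-1,4-dioxaspiro[4.5]decane
Product: 6 (S)-4-hydroxy-3-methylcyclohex-2-en-1-one, via epoxy ketone 5 (not isolated)
Conditions: SiO2, 10% aq. oxalic acid, CH2Cl2, rt; then Et3N, rt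
Reagents that add atoms: water, O
Why: Mild ketal hydrolysis followed by E1cB opening of the β,γ-epoxy ketone (C16–H removed, C4–O cleaved) gives the γ-hydroxy enone with the C3–O stereocentre untouched.

**Step 4**
Reactants: 6 (S)-4-hydroxy-3-methylcyclohex-2-en-1-one
Product: 7 (S)-4-[(tert-butyldimethylsilyl)oxy]-3-methylcyclohex-2-en-1-one
Conditions: t-BuMe2SiCl, imidazole, DMF, rt
Reagents that add atoms: tert-butyldimethylsilyl chloride, CC(C)(C)[Si](C)(C)Cl
Why: Silyl ether formation protects the C3 hydroxyl as a robust, bulky group that later steers the conjugate addition to the opposite face.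

**Step 5**
Reactants: 7 (S)-4-[(tert-butyldimethylsilyl)oxy]-3-methylcyclohex-2-en-1-one; 8 [2-(1,3-dioxan-2-yl)ethyl]magnesium bromide
Product: 10 (3S,4S)-4-[(tert-butyldimethylsilyl)oxy]-3-[2-(1,3-dioxan-2-yl)ethyl]-3-methylcyclohexan-1-one, via TMS enol ether 9 (not isolated)
Conditions: CuBr·SMe2 (20 mol%), Me3SiCl, THF, −78 to −30 °C; then aq. NH4Cl, dilute citric acid
Reagents that add atoms: none
Why: Copper-catalysed, Me3SiCl-accelerated conjugate addition in which the organocopper attacks C4 anti to the adjacent C3 silyloxy group, so the quaternary centre forms with its methyl cis to the C3 oxygen.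

**Step 6**
Reactants: 10 (3S,4S)-4-[(tert-butyldimethylsilyl)oxy]-3-[2-(1,3-dioxan-2-yl)ethyl]-3-methylcyclohexan-1-one
Product: 12 (7S,7aS)-7-[(tert-butyldimethylsilyl)oxy]-7a-methyl-1,2,5,6,7,7a-hexahydro-4H-inden-4-one, via keto aldehyde 11 (not isolated)
Conditions: p-TsOH·H2O (10 mol%), THF–H2O (4:1), 45 °C; then KOH, MeOH, rt
Reagents that add atoms: none
Why: Acetal hydrolysis and intramolecular aldol condensation (cyclopentene annulation) close ring B through C16–C7, the five-membered aldol being the only one that can dehydrate to a conjugated enone.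

**Step 7**
Reactants: 13 methyl propanoate
Product: 14 (Z)-tert-butyl[(1-methoxyprop-1-en-1-yl)oxy]dimethylsilane
Conditions: LiN(i-Pr)2, THF–DMPU (4:1), −78 °C; then t-BuMe2SiCl, −78 °C to rt
Reagents that add atoms: tert-butyldimethylsilyl chloride, CC(C)(C)[Si](C)(C)Cl
Why: Ireland-type ester enolisation in the presence of DMPU followed by O-silylation gives the (Z)-silyl ketene acetal.

**Step 8**
Reactants: 12 (7S,7aS)-7-[(tert-butyldimethylsilyl)oxy]-7a-methyl-1,2,5,6,7,7a-hexahydro-4H-inden-4-one; 14 (Z)-tert-butyl[(1-methoxyprop-1-en-1-yl)oxy]dimethylsilane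
Product: 16 methyl (2S)-2-[(3R,3aR,7S,7aS)-7-[(tert-butyldimethylsilyl)oxy]-7a-methyl-4-oxooctahydro-1H-inden-3-yl]propanoate, via TBS enol ether 15 (not isolated)
Conditions: IDPi Brønsted acid (BINOL-derived imidodiphosphorimidate with N-triflyl core, 2 mol%) as the enantiomer that leads to the (8S) adduct, toluene, −60 °C; then 1 M HCl, THF, 0 °C
Reagents that add atoms: none
Why: Proposed new method: a catalyst-controlled, doubly diastereoselective Mukaiyama–Michael addition under silylium counteranion-directed catalysis, in which the IDPi acid is silylated by 14, the silylium–IDPi ion pair activates the enone carbonyl of 12, and the ketene acetal attacks C7 anti to the angular C4 methyl through an open antiperiplanar transition state where the confined chiral anion over the C15–O side pushes the C8 methyl toward C6, setting C7 and C8 in one bond-forming event before silyl transfer gives 15 and acidic work-up protonates C16 anti to the new substituent to give the cis-fused ketone; the closest known reaction type is the IDPi- or disulfonimide-catalysed Mukaiyama–Michael addition of silyl ketene acetals to α,β-unsaturated esters and simple enones, not yet shown for a bicyclic enone next to a quaternary centre with control of the exocyclic α-stereocentre.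

**Step 9**
Reactants: 16 methyl (2S)-2-[(3R,3aR,7S,7aS)-7-[(tert-butyldimethylsilyl)oxy]-7a-methyl-4-oxooctahydro-1H-inden-3-yl]propanoate
Product: 17 C15 enol triflate of 16 (C15=C1)
Conditions: KN(SiMe3)2, THF, −78 °C; then PhNTf2, −78 to 0 °C
Reagents that add atoms: N-phenylbis(trifluoromethanesulfonimide), FC(F)(F)S(=O)(=O)N(c1ccccc1)S(=O)(=O)C(F)(F)F
Why: Kinetic enolisation at the less hindered C1 methylene and O-sulfonylation (enol triflate formation) give the C15=C1 vinyl triflate, leaving the ester α-hydrogen untouched at −78 °C.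

**Step 10**
Reactants: 17 C15 enol triflate of 16 (C15=C1)
Product: 18 aldehyde obtained from 17 by reduction of CO2Me (C9) to CHO
Conditions: i-Bu2AlH (1.1 equiv), CH2Cl2, −78 °C; aq. KNaC4H4O6 work-up
Reagents that add atoms: none
Why: Low-temperature DIBAL reduction stops at the tetrahedral aluminium hemiacetal, which gives the aldehyde on work-up, while vinyl triflate and silyl ether are inert.

**Step 11**
Reactants: 18 aldehyde obtained from 17 by reduction of CO2Me (C9) to CHO; 19 2-allyl-4,4,5,5-tetramethyl-1,3,2-dioxaborolane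
Product: 20 (9S)-homoallylic alcohol (C9–OH with C10H2–C11H=CH2)
Conditions: (S)-TRIP phosphoric acid (5 mol%), 4 Å MS, toluene, −30 °C
Reagents that add atoms: none
Why: Chiral phosphoric acid-catalysed allylboration through a chair-like six-membered transition state, with catalyst control and Felkin–Anh control from the C8 methyl centre matched to give the 8,9-syn (9S) alcohol.

**Step 12**
Reactants: 20 (9S)-homoallylic alcohol (C9–OH with C10H2–C11H=CH2); 21 propanoic anhydride
Product: 22 C9 propanoate of 20
Conditions: Et3N, DMAP (cat.), CH2Cl2, 0 °C to rt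
Reagents that add atoms: none
Why: DMAP-catalysed acylation puts the propanoate on the only free hydroxyl, fixing the ester pattern of the target early.

**Step 13**
Reactants: 22 C9 propanoate of 20; 23 (tributylstannyl)methanol
Product: 24 primary allylic alcohol (CH2OH = C17 on C15 with C15=C1)
Conditions: Pd(PPh3)4 (5 mol%), LiCl, 1,4-dioxane, 90 °C
Reagents that add atoms: none
Why: Stille cross-coupling of the vinyl triflate with the hydroxymethyl stannane gives the allylic alcohol, and without added base a Heck pathway onto the remote olefin cannot turn over.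

**Step 14**
Reactants: 25 3-methylbut-3-en-2-one
Product: 26 3,3-dimethoxy-2-methylbut-1-ene
Conditions: HC(OMe)3, p-TsOH·H2O (cat.), MeOH, 0 °C to rt
Reagents that add atoms: trimethyl orthoformate, COC(OC)OC
Why: Acid-catalysed ketalisation with trimethyl orthoformate as methanol source and water scavenger gives the ketal used as the Claisen partner.

**Step 15**
Reactants: 24 primary allylic alcohol (CH2OH = C17 on C15 with C15=C1); 26 3,3-dimethoxy-2-methylbut-1-ene
Product: 28 isopropenyl ketone with C1–C14H2–C13(=O)–C12(CH3)=CH2 arm and exocyclic C15=C17, via allyl dienyl ether 27 (not isolated)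
Conditions: EtCO2H (10 mol%), toluene, 110 °C, sealed tube, 4 Å MS
Reagents that add atoms: none
Why: Johnson-type ketal Claisen rearrangement, in which exchange and loss of methanol give the allyl dienyl ether whose [3,3] shift forms C1–C14 on the face anti to the C7 substituent at C16 (held pseudoaxial by allylic 1,2-strain), sets C1 and places the olefin at exocyclic C15=C17.

**Step 16**
Reactants: 28 isopropenyl ketone with C1–C14H2–C13(=O)–C12(CH3)=CH2 arm and exocyclic C15=C17
Product: 29 macrocyclic (11Z)-enone (C13 ketone)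
Conditions: second-generation Hoveyda–Grubbs catalyst RuCl2(SIMes)(=CH-C6H4-2-O-i-Pr) (10 mol%), toluene (1 mM), 80 °C
Reagents that add atoms: none
Why: Ring-closing metathesis between the allyl terminus and the isopropenyl ketone closes ring C, the bridged eleven-membered ring accommodating only the (Z)-trisubstituted olefin and the hindered exocyclic methylene expected to stay a spectator.

**Step 17**
Reactants: 29 macrocyclic (11Z)-enone (C13 ketone)
Product: 30 (13R)-allylic alcohol
Conditions: (S)-2-methyl-CBS-oxazaborolidine (0.3 equiv), catecholborane, toluene, −78 °C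
Reagents that add atoms: none
Why: Corey–Bakshi–Shibata reduction, in which the oxazaborolidine binds the ketone anti to the alkenyl (large) group and delivers hydride 1,2 to give the (13R) alcohol.

**Step 18**
Reactants: 30 (13R)-allylic alcohol; 31 acetic anhydride
Product: 33 target compound CNP0239696.1, via diol 32 (not isolated)
Conditions: HF·pyridine, pyridine–THF, 0 °C to rt; then 31, DMAP, rt
Reagents that add atoms: none
Why: Fluoride-mediated desilylation frees the C3 hydroxyl and DMAP-catalysed acetylation esterifies both secondary alcohols without touching any stereocentre.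

**Compound list**
1 | 3-methylcyclohex-2-en-1-one | CC1=CC(=O)CCC1 | starting material
2 | ethane-1,2-diol | OCCO | starting material
3 | 7-methyl-1,4-dioxaspiro[4.5]dec-7-ene | CC1=CCCC2(C1)OCCO2 | intermediate
4 | (7R,8S)-7,8-epoxy-7-methyl-1,4-dioxaspiro[4.5]decane | C[C@@]1(O2)CC3(OCCO3)CC[C@@H]12 | intermediate
5 | (3R,4S)-3,4-epoxy-3-methylcyclohexan-1-one | C[C@@]1(O2)CC(=O)CC[C@@H]12 | intermediate
6 | (S)-4-hydroxy-3-methylcyclohex-2-en-1-one | CC1=CC(=O)CC[C@@H]1O | intermediate
7 | (S)-4-[(tert-butyldimethylsilyl)oxy]-3-methylcyclohex-2-en-1-one | CC1=CC(=O)CC[C@@H]1O[Si](C)(C)C(C)(C)C | intermediate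
8 | [2-(1,3-dioxan-2-yl)ethyl]magnesium bromide | Br[Mg]CCC1OCCCO1 | starting material
9 | trimethylsilyl enol ether of 10 (C15–OSiMe3, C15=C16) | C[Si](C)(C)OC1=C[C@](C)(CCC2OCCCO2)[C@@H](O[Si](C)(C)C(C)(C)C)CC1 | intermediate
10 | (3S,4S)-4-[(tert-butyldimethylsilyl)oxy]-3-[2-(1,3-dioxan-2-yl)ethyl]-3-methylcyclohexan-1-one | O=C1C[C@](C)(CCC2OCCCO2)[C@@H](O[Si](C)(C)C(C)(C)C)CC1 | intermediate
11 | 3-[(1S,2S)-2-[(tert-butyldimethylsilyl)oxy]-1-methyl-5-oxocyclohexyl]propanal | O=C1C[C@](C)(CCC=O)[C@@H](O[Si](C)(C)C(C)(C)C)CC1 | intermediate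
12 | (7S,7aS)-7-[(tert-butyldimethylsilyl)oxy]-7a-methyl-1,2,5,6,7,7a-hexahydro-4H-inden-4-one | O=C1CC[C@H](O[Si](C)(C)C(C)(C)C)[C@@]2(C)CCC=C12 | intermediate
13 | methyl propanoate | CCC(=O)OC | starting material
14 | (Z)-tert-butyl[(1-methoxyprop-1-en-1-yl)oxy]dimethylsilane | C/C=C(\O[Si](C)(C)C(C)(C)C)OC | intermediate
15 | TBS enol ether of 16 (C15–OTBS, C15=C16) | CC(C)(C)[Si](C)(C)OC1=C2[C@H]([C@H](C)C(=O)OC)CC[C@]2(C)[C@@H](O[Si](C)(C)C(C)(C)C)CC1 | intermediate
16 | methyl (2S)-2-[(3R,3aR,7S,7aS)-7-[(tert-butyldimethylsilyl)oxy]-7a-methyl-4-oxooctahydro-1H-inden-3-yl]propanoate | O=C1CC[C@H](O[Si](C)(C)C(C)(C)C)[C@@]2(C)CC[C@@H]([C@H](C)C(=O)OC)[C@@H]12 | intermediate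
17 | C15 enol triflate of 16: methyl (2S)-2-[(3R,3aR,7S,7aS)-7-[(tert-butyldimethylsilyl)oxy]-7a-methyl-4-{[(trifluoromethyl)sulfonyl]oxy}-2,3,3a,6,7,7a-hexahydro-1H-inden-3-yl]propanoate | O=S(=O)(OC1=CC[C@H](O[Si](C)(C)C(C)(C)C)[C@@]2(C)CC[C@@H]([C@H](C)C(=O)OC)[C@@H]12)C(F)(F)F | intermediate
18 | aldehyde: 17 with CO2Me (C9) reduced to CHO, all centres as in 17 | O=S(=O)(OC1=CC[C@H](O[Si](C)(C)C(C)(C)C)[C@@]2(C)CC[C@@H]([C@H](C)C=O)[C@@H]12)C(F)(F)F | intermediate
19 | 2-allyl-4,4,5,5-tetramethyl-1,3,2-dioxaborolane | C=CCB1OC(C)(C)C(C)(C)O1 | starting material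
20 | (9S)-homoallylic alcohol: 18 with C9 as CH(OH)CH2CH=CH2, side chain (2S,3S)-3-hydroxyhex-5-en-2-yl at C7 | O=S(=O)(OC1=CC[C@H](O[Si](C)(C)C(C)(C)C)[C@@]2(C)CC[C@@H]([C@H](C)[C@@H](O)CC=C)[C@@H]12)C(F)(F)F | intermediate
21 | propanoic anhydride | CCC(=O)OC(=O)CC | starting material
22 | C9 propanoate of 20 | O=S(=O)(OC1=CC[C@H](O[Si](C)(C)C(C)(C)C)[C@@]2(C)CC[C@@H]([C@H](C)[C@@H](OC(=O)CC)CC=C)[C@@H]12)C(F)(F)F | intermediate
23 | (tributylstannyl)methanol | CCCC[Sn](CCCC)(CCCC)CO | starting material
24 | primary allylic alcohol: 22 with OTf replaced by CH2OH (C17), C15=C1 | OCC1=CC[C@H](O[Si](C)(C)C(C)(C)C)[C@@]2(C)CC[C@@H]([C@H](C)[C@@H](OC(=O)CC)CC=C)[C@@H]12 | intermediate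
25 | 3-methylbut-3-en-2-one | CC(=O)C(C)=C | starting material
26 | 3,3-dimethoxy-2-methylbut-1-ene | COC(C)(OC)C(C)=C | intermediate
27 | 3-methylbuta-1,3-dien-2-yl ether of 24 | C=C(C)C(=C)OCC1=CC[C@H](O[Si](C)(C)C(C)(C)C)[C@@]2(C)CC[C@@H]([C@H](C)[C@@H](OC(=O)CC)CC=C)[C@@H]12 | intermediate
28 | Claisen product: C1 bears CH2C(=O)C(CH3)=CH2 trans to C7, exocyclic C15=C17, C3–OTBS, C9 propanoate, C10–C11H=CH2 | C=C1[C@H](CC(=O)C(C)=C)C[C@H](O[Si](C)(C)C(C)(C)C)[C@@]2(C)CC[C@@H]([C@H](C)[C@@H](OC(=O)CC)CC=C)[C@@H]12 | intermediate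
29 | macrocyclic (11Z)-enone: target skeleton with C13 ketone and C3–OTBS | C=C1[C@H]2C[C@H](O[Si](C)(C)C(C)(C)C)[C@@]3(C)CC[C@@H]([C@H](C)[C@@H](OC(=O)CC)C/C=C(/C)C(=O)C2)[C@@H]13 | intermediate
30 | (13R)-allylic alcohol with C3–OTBS | C=C1[C@H]2C[C@H](O[Si](C)(C)C(C)(C)C)[C@@]3(C)CC[C@@H]([C@H](C)[C@@H](OC(=O)CC)C/C=C(/C)[C@H](O)C2)[C@@H]13 | intermediate
31 | acetic anhydride | CC(=O)OC(C)=O | starting material
32 | 3,13-diol 9-propanoate | C=C1[C@H]2C[C@H](O)[C@@]3(C)CC[C@@H]([C@H](C)[C@@H](OC(=O)CC)C/C=C(/C)[C@H](O)C2)[C@@H]13 | intermediate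
33 | CNP0239696.1, (1R,3S,4S,7R,8S,9S,13R,16S,11Z)-3,13-diacetate 9-propanoate | C=C1[C@H]2C[C@H](OC(C)=O)[C@@]3(C)CC[C@@H]([C@H](C)[C@@H](OC(=O)CC)C/C=C(/C)[C@H](OC(C)=O)C2)[C@@H]13 | target

**Step count and risks**
Total: 18 steps. Longest linear sequence: 16 steps (steps 1–6, 8–13, 15–18); steps 7 and 14 prepare 14 and 26.

The three steps most likely to fail:

Step 5, where the quaternary carbon must form next to the silyloxy-bearing carbon by copper-catalysed conjugate addition.

Step 8, the proposed catalyst-controlled Mukaiyama–Michael addition; the C8 configuration is the uncertain point. The fallback uses known chemistry and sets out from 12. A substrate-controlled Mukaiyama–Michael addition of commercial 1-(tert-butyldimethylsilyloxy)-1-methoxyethene under Tf2NH catalysis (CH2Cl2, −78 °C) gives the bis-silylated acetate adduct F1, with C7 set anti to the angular methyl. Ester enolate formation with LiN(i-Pr)2 and methylation with MeI (THF, −78 °C) then sets C8 under allylic 1,3-strain control (H7 eclipses the enolate, MeI enters anti to the C16 branch) and gives TBS enol ether 15, where the route is rejoined (acid work-up to 16).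

Step 16, the ring-closing metathesis. An eleven-membered trisubstituted olefin must form, while the carbene at C11 could instead close a seven-membered ring onto the exocyclic C15 methylene. The fallback sets out from 28. Chemoselective epoxidation of the electron-rich 1,1-dialkyl exocyclic olefin (m-CPBA, NaHCO3, CH2Cl2, 0 °C) gives spiro-epoxide F2; the isopropenyl ketone is deactivated and the monosubstituted olefin reacts more slowly. Ring-closing metathesis under the step 16 conditions gives epoxy macrocycle F3. Rhenium-catalysed deoxygenation (MeReO3, PPh3, benzene, rt) restores the exocyclic olefin and rejoins the route at 29.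

**Further compounds**
F1 | step 8 | methyl 2-[(3S,7S,7aS)-4,7-bis[(tert-butyldimethylsilyl)oxy]-7a-methyl-2,3,5,6,7,7a-hexahydro-1H-inden-3-yl]acetate | CC(C)(C)[Si](C)(C)OC1=C2[C@H](CC(=O)OC)CC[C@]2(C)[C@@H](O[Si](C)(C)C(C)(C)C)CC1
F2 | step 16 | spiro-epoxide of 28 (oxirane from C15=C17, oxygen anti to C7) | C1O[C@@]12[C@H](CC(=O)C(C)=C)C[C@H](O[Si](C)(C)C(C)(C)C)[C@@]3(C)CC[C@@H]([C@H](C)[C@@H](OC(=O)CC)CC=C)[C@@H]23
F3 | step 16 | spiro-epoxide of 29 (oxirane from C15=C17, oxygen anti to C7) | C1O[C@@]12[C@H]3C[C@H](O[Si](C)(C)C(C)(C)C)[C@@]4(C)CC[C@@H]([C@H](C)[C@@H](OC(=O)CC)C/C=C(/C)C(=O)C3)[C@@H]24
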